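The synthesis rests on cutting the C4–C4a bond of ring C. The precursor is an (E)-3-aryloxyacrylic acid that already holds the O1–C2 vinyl ether link, ring B on C2 and the C3 oxygen as a benzyl enol ether. Once its carboxyl group is activated, ring A captures the acyl carbon, so a single operation closes the pyranone and completes the flavonol skeleton. The feature exploited lies in ring A: O1, the C5 oxygen and the C7 oxygen all direct to C4a, and the phenol-derived ring has a mirror plane through its C1 and C4, so its C2 and C6 are interchangeable and an 8-methoxy isomer is impossible. The acid-sensitive prenyl ether is attached afterwards.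

Key step: step 11

Assumption: the enol triflate, the aryl vinyl ether ester, the derived acid and its mixed anhydride are drawn as E isomers (carbonyl carbon cis to the triflyloxy or aryloxy group). Any Z isomer is carried along because it converges on the same flavone in the ring closure. The keto ester is racemic and its stereocentre vanishes on enol triflate formation.

Step 1
Reactants: 1 methyl 3,5-dihydroxy-4-methoxybenzoate
Product: 2 methyl 3,5-bis(benzyloxy)-4-methoxybenzoate
Conditions: BnBr (2.3 equiv), K2CO3, DMF, 60 °C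
Reagents that add atoms: benzyl bromide, BrCc1ccccc1
Why: Williamson ether synthesis on the two equivalent phenols, with the methyl ester and methyl ether inert to carbonate base.

Step 2
Reactants: 2 methyl 3,5-bis(benzyloxy)-4-methoxybenzoate
Product: 3 [3,5-bis(benzyloxy)-4-methoxyphenyl]methanol
Conditions: LiAlH4, THF, 0 °C → rt
Reagents that add atoms: none
Why: Hydride reduction of the ester to the primary benzylic alcohol, which touches none of the three aryl ethers.

Step 3
Reactants: 3 [3,5-bis(benzyloxy)-4-methoxyphenyl]methanol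
Product: 4 3,5-bis(benzyloxy)-4-methoxybenzaldehyde
Conditions: MnO2 (activated, excess), CH2Cl2, rt
Reagents that add atoms: none
Why: Selective heterogeneous oxidation of a benzylic alcohol, which stops cleanly at the aldehyde.

Step 4
Reactants: 4 3,5-bis(benzyloxy)-4-methoxybenzaldehyde
Product: 6 3,5-bis(benzyloxy)-4-methoxyphenol, via aryl formate 5 (not isolated)
Conditions: mCPBA, CH2Cl2, 0 °C → rt; aq. Na2SO3/NaHCO3 wash; then cat. K2CO3, MeOH, rt
Reagents that add atoms: mCPBA, OOC(=O)c1cccc(Cl)c1
Why: Baeyer-Villiger oxidation, in which the trioxygenated aryl group migrates in preference to hydride, the formate shields the easily oxidised phenol from excess peracid, and mild methanolysis then frees it.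

Step 5
Reactants: 7 4-hydroxybenzoic acid
Product: 8 4-(pivaloyloxy)benzoic acid
Conditions: PivCl (1.1 equiv), NaOH (2.2 equiv), H2O–THF, 0 °C; then HCl to pH 2
Reagents that add atoms: pivaloyl chloride, CC(C)(C)C(Cl)=O
Why: Schotten-Baumann acylation of the phenoxide (any mixed anhydride at the carboxylate is hydrolysed back), giving a hindered ester that should resist the enolate, phenoxide and acid of later steps and that deactivates ring B.

Step 6
Reactants: 9 benzyloxyacetic acid
Product: 10 tert-butyl 2-(benzyloxy)acetate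
Conditions: Cl3CC(=NH)Ot-Bu, cat. BF3·OEt2, CH2Cl2–cyclohexane, rt
Reagents that add atoms: tert-butyl 2,2,2-trichloroacetimidate, CC(C)(C)OC(=N)C(Cl)(Cl)Cl
Why: Acid-catalysed O-tert-butylation of the carboxylic acid by the imidate leaves the benzyl ether untouched and installs an ester that can later be removed without base or hydrogen.

Step 7
Reactants: 8 4-(pivaloyloxy)benzoic acid; 10 tert-butyl 2-(benzyloxy)acetate
Product: 12 tert-butyl 2-(benzyloxy)-3-oxo-3-[4-(pivaloyloxy)phenyl]propanoate (racemic), via acid chloride 11 (not isolated)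
Conditions: 8: (COCl)2, cat. DMF, CH2Cl2, rt, evaporate; 10 (2 equiv): LiN(SiMe3)2 (2.1 equiv), THF, −78 °C; add 11, −78 °C; aq. NH4Cl
Reagents that add atoms: none
Why: Crossed Claisen-type C-acylation, in which the lithium enolate of the tert-butyl ester (slow to self-condense) attacks the far more electrophilic aroyl chloride, the second equivalent of enolate deprotonates the acidic keto ester and stops further acylation, and the pivalate is left alone at −78 °C.

Step 8
Reactants: 12 tert-butyl 2-(benzyloxy)-3-oxo-3-[4-(pivaloyloxy)phenyl]propanoate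
Product: 13 tert-butyl (E)-2-(benzyloxy)-3-[4-(pivaloyloxy)phenyl]-3-(trifluoromethylsulfonyloxy)prop-2-enoate
Conditions: Tf2O, Et3N, LiOTf, CH2Cl2, 0 °C
Reagents that add atoms: triflic anhydride, O=S(=O)(OS(=O)(=O)C(F)(F)F)C(F)(F)F
Why: Soft enolisation and O-sulfonylation of a β-keto ester, in which Li+ ties the enolate oxygen to the ester carbonyl and the aryl group avoids the bulky ester, so the triflate should form mainly cis to CO2t-Bu (E), the geometry needed later.

Step 9
Reactants: 13 tert-butyl (E)-2-(benzyloxy)-3-[4-(pivaloyloxy)phenyl]-3-(trifluoromethylsulfonyloxy)prop-2-enoate; 6 3,5-bis(benzyloxy)-4-methoxyphenol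
Product: 14 tert-butyl (E)-2-(benzyloxy)-3-[3,5-bis(benzyloxy)-4-methoxyphenoxy]-3-[4-(pivaloyloxy)phenyl]prop-2-enoate
Conditions: Cs2CO3 (1.2 equiv), MeCN, 0 °C → rt, Ar
Reagents that add atoms: none
Why: Nucleophilic vinylic substitution by addition-elimination, in which the unhindered phenoxide adds to the β-carbon of the triflyloxyacrylate and the short-lived ester enolate expels triflate before it rotates, so the aryloxy group should replace the triflate with retention (E).

Step 10
Reactants: 14 tert-butyl (E)-2-(benzyloxy)-3-[3,5-bis(benzyloxy)-4-methoxyphenoxy]-3-[4-(pivaloyloxy)phenyl]prop-2-enoate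
Product: 15 (E)-2-(benzyloxy)-3-[3,5-bis(benzyloxy)-4-methoxyphenoxy]-3-[4-(pivaloyloxy)phenyl]prop-2-enoic acid
Conditions: CF3CO2H–CH2Cl2 (1:4, anhydrous), 0 °C → rt; evaporate with toluene
Reagents that add atoms: none
Why: Acidolysis of the tert-butyl ester by alkyl-oxygen cleavage needs neither base nor nucleophile, so the pivalate, the benzyl ethers and the ester-deactivated enol ether should survive as long as water is excluded.

Step 11
Reactants: 15 (E)-2-(benzyloxy)-3-[3,5-bis(benzyloxy)-4-methoxyphenoxy]-3-[4-(pivaloyloxy)phenyl]prop-2-enoic acid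
Product: 17 3,5,7-tris(benzyloxy)-6-methoxy-4'-(pivaloyloxy)flavone, via mixed trifluoroacetic anhydride 16 (not isolated)
Conditions: (CF3CO)2O (3 equiv), CH2Cl2 (0.02 M), 0 °C → rt; aq. NaHCO3
Reagents that add atoms: none
Why: (CF3CO)2O turns acid 15 into mixed anhydride 16, which ionises with help from the liberated CF3CO2H to an acylium ion stabilised through the C2=C3 bond by the aryloxy oxygen; the free ring A carbon next to the vinyl ether oxygen attacks it, and proton loss from the arenium ion gives the 4-pyranone, acrylic C1 becoming C4. The closest known reaction type is the classical flavone and chromone synthesis by cyclodehydration of 3-aryloxyacrylic acids, an intramolecular Friedel-Crafts acylation, here driven by an anhydride activator as is usual for electron-rich arenes. Ring C closes in a six-membered exo mode (6-exo-trig at the anhydride carbonyl, 6-exo-dig if the free acylium ion reacts), because the C=O bond under attack stays outside the new ring. No stereocentre is created, and the alkene geometry is not decisive, since the donor-acceptor character of the activated acid lowers the barrier to rotation about C2-C3, so that any Z isomer drains away through the E isomer. The step needs regioselectivity on ring A, and the substrate supplies it by symmetry: both free carbons of the 3,5-dibenzyloxy-4-methoxyphenyl ether are equivalent and each is activated by three oxygens, so only the 5,7-dibenzyloxy-6-methoxy pattern can result and mild activation is enough. It also needs chemoselectivity against closure onto ring B (indenone formation from the Z isomer), which is secured because the ring B ortho carbons lie meta to an oxygen that is further deactivated as its pivalate.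

Step 12
Reactants: 17 3,5,7-tris(benzyloxy)-6-methoxy-4'-(pivaloyloxy)flavone
Product: 18 3,5,7-trihydroxy-6-methoxy-4'-(pivaloyloxy)flavone
Conditions: H2 (1 atm), 10% Pd/C, THF–MeOH, rt
Reagents that add atoms: none
Why: Catalytic hydrogenolysis of the three benzylic C–O bonds is done before any alkene is present, and it leaves the pivalate, the methyl ether and the conjugated C2=C3 bond of the pyranone intact at 1 atm.

Step 13
Reactants: 18 3,5,7-trihydroxy-6-methoxy-4'-(pivaloyloxy)flavone
Product: 19 5-hydroxy-6-methoxy-3,7-bis(methoxymethoxy)-4'-(pivaloyloxy)flavone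
Conditions: MOMCl (2.3 equiv), i-Pr2NEt, CH2Cl2, 0 °C → rt
Reagents that add atoms: chloromethyl methyl ether, COCCl
Why: Methoxymethyl acetal protection by O-alkylation takes the acidic 7-OH and 3-OH, while the 5-OH is hydrogen-bonded to C4=O, flanked by the 6-methoxy group and should stay free.

Step 14
Reactants: 19 5-hydroxy-6-methoxy-3,7-bis(methoxymethoxy)-4'-(pivaloyloxy)flavone; 20 prenyl bromide (1-bromo-3-methylbut-2-ene)
Product: 22 5-hydroxy-6-methoxy-3,7-bis(methoxymethoxy)-4'-(3-methylbut-2-enyloxy)flavone, via 4'-phenol 21 (not isolated)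
Conditions: K2CO3 (2.5 equiv), MeOH–THF, rt; evaporate; 20 (1.1 equiv), DMF, 0 °C → rt
Reagents that add atoms: none
Why: Base-catalysed transesterification frees the 4'-phenoxide, the only unchelated oxyanion, and Williamson alkylation (SN2 at the primary allylic carbon) then gives the prenyl ether while the chelated 5-OH does not react under these mild conditions.

Step 15
Reactants: 22 5-hydroxy-6-methoxy-3,7-bis(methoxymethoxy)-4'-(3-methylbut-2-enyloxy)flavone
Product: 23 3,5,7-trihydroxy-6-methoxy-4'-(3-methylbut-2-enyloxy)flavone (target)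
Conditions: HCl (0.5 M in MeOH), CH2Cl2, 0 °C → rt, followed closely; aq. NaHCO3
Reagents that add atoms: none
Why: Acid-catalysed transacetalisation works because the acetals ionise to the oxygen-stabilised methoxymethyl cation far more easily than the aryl prenyl ether ionises to an allyl cation, so dilute acid at or below room temperature should remove both acetals selectively.

Compound list
1 | methyl 3,5-dihydroxy-4-methoxybenzoate | COC(=O)c1cc(O)c(OC)c(O)c1 | starting material
2 | methyl 3,5-bis(benzyloxy)-4-methoxybenzoate | COC(=O)c1cc(OCc2ccccc2)c(OC)c(OCc2ccccc2)c1 | intermediate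
3 | [3,5-bis(benzyloxy)-4-methoxyphenyl]methanol | OCc1cc(OCc2ccccc2)c(OC)c(OCc2ccccc2)c1 | intermediate
4 | 3,5-bis(benzyloxy)-4-methoxybenzaldehyde | O=Cc1cc(OCc2ccccc2)c(OC)c(OCc2ccccc2)c1 | intermediate
5 | 3,5-bis(benzyloxy)-4-methoxyphenyl formate | O=COc1cc(OCc2ccccc2)c(OC)c(OCc2ccccc2)c1 | intermediate
6 | 3,5-bis(benzyloxy)-4-methoxyphenol | Oc1cc(OCc2ccccc2)c(OC)c(OCc2ccccc2)c1 | intermediate
7 | 4-hydroxybenzoic acid | OC(=O)c1ccc(O)cc1 | starting material
8 | 4-(pivaloyloxy)benzoic acid | CC(C)(C)C(=O)Oc1ccc(cc1)C(O)=O | intermediate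
9 | benzyloxyacetic acid | OC(=O)COCc1ccccc1 | starting material
10 | tert-butyl 2-(benzyloxy)acetate | CC(C)(C)OC(=O)COCc1ccccc1 | intermediate
11 | 4-(pivaloyloxy)benzoyl chloride | CC(C)(C)C(=O)Oc1ccc(cc1)C(Cl)=O | intermediate
12 | tert-butyl 2-(benzyloxy)-3-oxo-3-[4-(pivaloyloxy)phenyl]propanoate (racemic) | CC(C)(C)OC(=O)C(OCc1ccccc1)C(=O)c1ccc(OC(=O)C(C)(C)C)cc1 | intermediate
13 | tert-butyl (E)-2-(benzyloxy)-3-[4-(pivaloyloxy)phenyl]-3-(trifluoromethylsulfonyloxy)prop-2-enoate | CC(C)(C)OC(=O)/C(OCc1ccccc1)=C(\OS(=O)(=O)C(F)(F)F)c1ccc(OC(=O)C(C)(C)C)cc1 | intermediate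
14 | tert-butyl (E)-2-(benzyloxy)-3-[3,5-bis(benzyloxy)-4-methoxyphenoxy]-3-[4-(pivaloyloxy)phenyl]prop-2-enoate | CC(C)(C)OC(=O)/C(OCc1ccccc1)=C(\Oc1cc(OCc2ccccc2)c(OC)c(OCc2ccccc2)c1)c1ccc(OC(=O)C(C)(C)C)cc1 | intermediate
15 | (E)-2-(benzyloxy)-3-[3,5-bis(benzyloxy)-4-methoxyphenoxy]-3-[4-(pivaloyloxy)phenyl]prop-2-enoic acid | OC(=O)/C(OCc1ccccc1)=C(\Oc1cc(OCc2ccccc2)c(OC)c(OCc2ccccc2)c1)c1ccc(OC(=O)C(C)(C)C)cc1 | intermediate
16 | (E)-2-(benzyloxy)-3-[3,5-bis(benzyloxy)-4-methoxyphenoxy]-3-[4-(pivaloyloxy)phenyl]prop-2-enoic trifluoroacetic anhydride | O=C(OC(=O)C(F)(F)F)/C(OCc1ccccc1)=C(\Oc1cc(OCc2ccccc2)c(OC)c(OCc2ccccc2)c1)c1ccc(OC(=O)C(C)(C)C)cc1 | intermediate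
17 | 3,5,7-tris(benzyloxy)-6-methoxy-4'-(pivaloyloxy)flavone | COc1c(OCc2ccccc2)cc3oc(-c4ccc(OC(=O)C(C)(C)C)cc4)c(OCc4ccccc4)c(=O)c3c1OCc1ccccc1 | intermediate
18 | 3,5,7-trihydroxy-6-methoxy-4'-(pivaloyloxy)flavone | COc1c(O)cc2oc(-c3ccc(OC(=O)C(C)(C)C)cc3)c(O)c(=O)c2c1O | intermediate
19 | 5-hydroxy-6-methoxy-3,7-bis(methoxymethoxy)-4'-(pivaloyloxy)flavone | COCOc1cc2oc(-c3ccc(OC(=O)C(C)(C)C)cc3)c(OCOC)c(=O)c2c(O)c1OC | intermediate
20 | prenyl bromide (1-bromo-3-methylbut-2-ene) | CC(C)=CCBr | starting material
21 | 5-hydroxy-2-(4-hydroxyphenyl)-6-methoxy-3,7-bis(methoxymethoxy)chromen-4-one | COCOc1cc2oc(-c3ccc(O)cc3)c(OCOC)c(=O)c2c(O)c1OC | intermediate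
22 | 5-hydroxy-6-methoxy-3,7-bis(methoxymethoxy)-4'-(3-methylbut-2-enyloxy)flavone | COCOc1cc2oc(-c3ccc(OCC=C(C)C)cc3)c(OCOC)c(=O)c2c(O)c1OC | intermediate
23 | 3,5,7-trihydroxy-6-methoxy-4'-(3-methylbut-2-enyloxy)flavone | COc1c(O)cc2oc(-c3ccc(OCC=C(C)C)cc3)c(O)c(=O)c2c1O | target

Total step count: 15.
Longest linear sequence: 11 steps (steps 1–4, then 9–15).

Steps most likely to fail

**Step 11.**
- What may go wrong: the enol ether carbon may be protonated before acylation, leading to loss of CO2 or to cleavage of the vinyl ether. Ring A may be trifluoroacetylated intermolecularly. Geometric interconversion may be too slow, so that part of the material cannot reach ring A.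
- Fallback: it sets out from ester 14 and comes back at flavone 17. It makes the same bond without acid by turning ring A into a discrete carbanion.
- Iodination with N-iodosuccinimide (cat. CF3CO2H, MeCN, 0 °C) at one of the two equivalent free ring A carbons should give tert-butyl (E)-2-(benzyloxy)-3-[3,5-bis(benzyloxy)-2-iodo-4-methoxyphenoxy]-3-[4-(pivaloyloxy)phenyl]prop-2-enoate F1.
- Iodine-lithium exchange with n-BuLi in THF at −100 °C is followed at once by Parham cyclisation onto the neighbouring tert-butyl ester. Expulsion of tert-butoxide should deliver 17.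

**Step 9.**
- What may go wrong: the phenoxide may attack the sulfur of the triflate instead of carbon, an S–O cleavage that returns the keto ester enolate. Addition to the hindered β-carbon may be sluggish, because the α-benzyloxy group damps its electrophilicity. On long reaction times the pivaloyl group may slowly transfer to the phenoxide.

**Step 15.**
- What may go wrong: the acid may ionise the allylic C–O bond of the prenyl ether, or add methanol across its alkene, while the slower 7-O-acetal is still being cleaved.
- Fallback: it sets out from triol 18 and comes back at target 23. It replaces acid-labile acetals by fluoride-labile ones.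
- SEMCl and i-Pr2NEt in CH2Cl2 should give 5-hydroxy-6-methoxy-4'-(pivaloyloxy)-3,7-bis{[2-(trimethylsilyl)ethoxy]methoxy}flavone F2.
- K2CO3 in MeOH frees 5-hydroxy-2-(4-hydroxyphenyl)-6-methoxy-3,7-bis{[2-(trimethylsilyl)ethoxy]methoxy}chromen-4-one F3.
- Bromide 20 with K2CO3 in DMF gives 5-hydroxy-6-methoxy-4'-(3-methylbut-2-enyloxy)-3,7-bis{[2-(trimethylsilyl)ethoxy]methoxy}flavone F4.
- Bu4NF in THF–DMPU at 50 °C triggers fragmentation of both groups under basic conditions, to which an aryl prenyl ether is inert, giving 23 after neutralisation.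

Further compounds
F1 | step 11 | tert-butyl (E)-2-(benzyloxy)-3-[3,5-bis(benzyloxy)-2-iodo-4-methoxyphenoxy]-3-[4-(pivaloyloxy)phenyl]prop-2-enoate | CC(C)(C)OC(=O)/C(OCc1ccccc1)=C(\Oc1cc(OCc2ccccc2)c(OC)c(OCc2ccccc2)c1I)c1ccc(OC(=O)C(C)(C)C)cc1
F2 | step 15 | 5-hydroxy-6-methoxy-4'-(pivaloyloxy)-3,7-bis{[2-(trimethylsilyl)ethoxy]methoxy}flavone | COc1c(OCOCC[Si](C)(C)C)cc2oc(-c3ccc(OC(=O)C(C)(C)C)cc3)c(OCOCC[Si](C)(C)C)c(=O)c2c1O
F3 | step 15 | 5-hydroxy-2-(4-hydroxyphenyl)-6-methoxy-3,7-bis{[2-(trimethylsilyl)ethoxy]methoxy}chromen-4-one | COc1c(OCOCC[Si](C)(C)C)cc2oc(-c3ccc(O)cc3)c(OCOCC[Si](C)(C)C)c(=O)c2c1O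
F4 | step 15 | 5-hydroxy-6-methoxy-4'-(3-methylbut-2-enyloxy)-3,7-bis{[2-(trimethylsilyl)ethoxy]methoxy}flavone | COc1c(OCOCC[Si](C)(C)C)cc2oc(-c3ccc(OCC=C(C)C)cc3)c(OCOCC[Si](C)(C)C)c(=O)c2c1O
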